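All runs were computed with made-up constants; scatter was added.

**The question.** How much target does the flask with c(starting material) of 0.20 M hold at its best, when, and how early does it pass 15%? The alder and ash runs bracket it, with 0.10 M and 0.40 M under the same feed and the same gas.

common to all: gas phase 14 mM (held)

| flask | starting material | remark | time |
|---|---|---|---|
| alder | 0.10 M (fed, over 2.5 min) | run made earlier |  |
| ash | 0.40 M (fed, over 2.5 min) | run made earlier |  |
| flask | 0.20 M (fed, over 2.5 min) |  | 40 min |

| run | time / min | target / % | starting material / % |
|---|---|---|---|
| alder | 1.33 | 8.1 | 42.1 |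
| alder | 2.00 | 15.6 | 56.8 |
| alder | 4.00 | 29.7 | 40.1 |
| alder | 6.00 | 30.5 | 20.2 |
| alder | 12.0 | 19.8 | 2.4 |
| alder | 20.0 | 16.5 | 0.6 |
| alder | 30.0 | 13.2 | 0 |
| ash | 1.33 | 7.3 | 43.6 |
| ash | 2.00 | 11.0 | 61.8 |
| ash | 4.00 | 23.1 | 51.8 |
| ash | 6.00 | 26.7 | 28.6 |
| ash | 12.0 | 21.2 | 3.5 |
| ash | 20.0 | 15.7 | 0.3 |
| ash | 30.0 | 12.6 | 0 |

(scatter of a reading: 0.5 percentage points)

1. time, not beyond 40 min, at which the flask holds most target
2. the amount of target, in percent of the starting material charged, at that time
3. the first time at which target reaches 15%, in the same percent, in min

- at the start none of the gas phase is in solution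
- percentages count the whole charge, also what has not yet gone in

**First instants.** No gas is in solution at the start, and starting material is still arriving. At 2.00 min, with 80.0% of the charge in, the alder run holds 15.6% target and the ash run 11.0%, so the larger charge already lags.

**The middle.** With the feed over, starting material falls in the alder and ash runs and target nears its top. At 6.00 min the alder run reads 30.5% target and the ash run 26.7%. Across two doublings of charge that gap comes to 1.9 percentage points per doubling. This doubling penalty, the target lost near the top per doubling of charge, is a small correction to a large height. The flask has twice the alder charge, so the reckoning here gives 28.6%.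

**The end.** Target then falls in both runs, to 13.2% in the alder run and 12.6% in the ash run at 30.0 min, with starting material at 0%.

**The forecast.** It expects a peak of 29.5% (27.7% to 31.2%) at 5.7 min (4.8 min to 6.7 min), since the flask “sits midway on a log scale”, and 15% at 2.3 min (2 min to 2.7 min). Its height stands above the reckoning here, which uses the readings at 6.00 min and not estimated tops.

**The result.** The flask reaches 29.0% at 5.21 min and passes 15% at 2.11 min, inside the forecast's ranges.

    gas phase ⇌ dissolved gas, rate k1*(csat - [dissolved gas]) (kL = 0.143 s⁻¹)
    starting material + dissolved gas → target (k = 0.443 M⁻¹ s⁻¹)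
    starting material → side product (k = 6.52 × 10⁻⁴ s⁻¹)
    dissolved gas → decomposed reagent (k = 0.0113 s⁻¹)
    target → over-reaction product (k = 0.00117 s⁻¹)
    target ⇌ isomer of the product (K = 2.50, k = 0.00603 s⁻¹)

**Stage by stage.** At 5.21 min the flask still held 30.2% starting material beside 0.0110 M dissolved gas, with target at 29.0% and isomer of the product at 25.6%. By 20.0 min the flask had 0.121% starting material, 15.6% target and 27.9% over-reaction product. The penalty's 28.6%, reckoned for 6.00 min, lies below the flask's best and above its 28.1% at 6.51 min. For a neighbour flask with 0.80 M, twice the ash charge, the penalty gives 24.8% at 6.00 min, and the best of that neighbour flask is 22.3%.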